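**Strategy.** Ring A is opened at C1–C10 and C3–C4 (labdane numbering), the bonds that flank the two quaternary carbons C4 and C10 on either side of C5. (1S,5S)-Verbenone (1) already contains ring B (C5–C10), the C8 oxygen, C5 with its hydrogen and C4 with both methyls. Its enone β-carbon (C10) and its cyclobutane carbon C4, bonded to the α-carbon C7, act as a chiral 1,3-dielectrophile. In one TiCl4-mediated operation allyltrimethylsilane (2) is added to C10, the cyclobutane is cleaved and the C4 cation closes onto the allyl terminus, giving the trans-decalin. α′-Alkylation at C9, methylenation of C8, a Horner–Wadsworth–Emmons reaction and malonylation complete the target.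

Key step: step 1

Remark on the chemistry: labdane numbering is used for all intermediates (ring A = C1–C5 and C10; ring B = C5–C10); C2 (chloride) of 5, 6, 8 and 9 and C9 of 9 are carried as epimer mixtures because step 4 erases the first and resets the second; both enantiomers of verbenone are assumed to be commercial, and the (1S,5S)-(−) form is the one needed.

Step 1
Reactants: 1 (1S,5S)-(−)-verbenone; 2 allyltrimethylsilane
Product: 5 (4aR,8aR)-7-chloro-5,5,8a-trimethyl-3,4,4a,5,6,7,8,8a-octahydronaphthalen-2(1H)-one (trans-fused; C2 epimers), via allyl ketone 3 (not isolated), via tertiary chloride 4 (not isolated)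
Conditions: TiCl4 (2.2 equiv), CH2Cl2, −78 °C; then i-PrOH (1.0 equiv), −78 → 20 °C
Reagents that add atoms: titanium tetrachloride, Cl[Ti](Cl)(Cl)Cl
Why: Proposed new method: TiCl4 activates the enone and the allylsilane delivers its γ-carbon to C10 (Hosomi–Sakurai 1,4-addition, C1–C10); i-PrOH turns the titanium enolate into ketone 3, whose TiCl4 complex heterolyses the strained bond between the α-carbon C7 and C4 to give the tertiary C4 cation (stored as chloride 4) and the C7=C8 titanium enolate, and the cation then adds to the terminal alkene carbon C3 while chloride caps C2 (C3–C4). The closest known reaction types are the Hosomi–Sakurai reaction, the Lewis-acid cleavage of pinan-2-one-type cyclobutanes with capture of the tertiary cation by a nucleophile held on the neighbouring ring carbon (as in terpenylations of resorcinols with pinane enones), and the Lewis-acid-mediated addition of tertiary alkyl chlorides to terminal alkenes, which stops at the 1:1 adduct because the secondary chloride formed ionises far less readily than the tertiary chloride consumed. Ring A closes in the 6-endo-trig mode (Markovnikov; the 5-exo alternative would need a primary cation) through a chair-like arrangement in which C1 on C10 and C4 on C5 are both equatorial on ring B. C10 is set by the substrate, since the allyl group enters anti to the CMe2 bridge and therefore trans to the C4 substituent on C5, so closure can only give the trans-fused decalin with the C10 methyl anti to H5; C5 is carried over unchanged from 1 and C2 is formed without control and erased in step 4. The step needs 1,4- rather than 1,2-allylation, which is the normal outcome for allylsilanes and TiCl4 on enones, and cleavage of C7–C4 rather than C5–C4, which is secured because C5–C4 cleavage is a vinylogous process open only to the enone and is shut off once C10 is saturated.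

Step 2
Reactants: 5 (4aR,8aR)-7-chloro-5,5,8a-trimethyl-3,4,4a,5,6,7,8,8a-octahydronaphthalen-2(1H)-one
Product: 6 (4aR,8aR)-7-chloro-5,5,8a-trimethyl-4a,5,6,7,8,8a-hexahydronaphthalen-2(1H)-one (C8 ketone conjugated to C6=C7)
Conditions: IBX (2.0 equiv), DMSO, 75 °C
Reagents that add atoms: none
Why: IBX dehydrogenates the ketone through its enol to the conjugated enone (IBX-mediated α,β-dehydrogenation), and because C10 is quaternary only C6–C7 can be desaturated, which leaves C9 as the sole α′ position while C5 and C10 stay untouched.

Step 3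
Reactants: 6 (4aR,8aR)-7-chloro-5,5,8a-trimethyl-4a,5,6,7,8,8a-hexahydronaphthalen-2(1H)-one; 7 2-(2-bromoethyl)-2-methyl-1,3-dioxolane
Product: 9 (4aR,8aR)-7-chloro-5,5,8a-trimethyl-1-[2-(2-methyl-1,3-dioxolan-2-yl)ethyl]-4a,5,6,7,8,8a-hexahydronaphthalen-2(1H)-one (C9 epimers), via lithium dienolate 8 (not isolated)
Conditions: LiN(i-Pr)2, THF, −78 °C; then 7, HMPA, −78 → 0 °C
Reagents that add atoms: none
Why: Kinetic deprotonation of the enone occurs at its only α′ carbon, C9, and the cross-conjugated lithium dienolate 8 is alkylated by the primary bromide (SN2 enolate alkylation) to attach C11–C13 and C16 as a masked methyl ketone; the electrophile is expected to enter anti to the axial C10 methyl, but C9 is reset in step 4.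

Step 4
Reactants: 9 (4aR,8aR)-7-chloro-5,5,8a-trimethyl-1-[2-(2-methyl-1,3-dioxolan-2-yl)ethyl]-4a,5,6,7,8,8a-hexahydronaphthalen-2(1H)-one
Product: 10 (1S,4aR,8aR)-5,5,8a-trimethyl-1-[2-(2-methyl-1,3-dioxolan-2-yl)ethyl]octahydronaphthalen-2(1H)-one
Conditions: Li, liquid NH3, t-BuOH (1 equiv), THF, −78 °C; NH4Cl; then NaOMe, MeOH, 25 °C
Reagents that add atoms: none
Why: Dissolving-metal (Birch-type) conditions reduce C6=C7 of the enone via the lithium enolate and cleave the secondary C2–Cl bond while the dioxolane survives, and the methoxide equilibration then epimerises C9 (α to the C8 ketone) to the isomer expected to be thermodynamically preferred, with the side chain equatorial and cis to the C10 methyl as in the target.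

Step 5
Reactants: 10 (1S,4aR,8aR)-5,5,8a-trimethyl-1-[2-(2-methyl-1,3-dioxolan-2-yl)ethyl]octahydronaphthalen-2(1H)-one; 11 methyltriphenylphosphonium bromide
Product: 13 4-[(1R,4aR,8aR)-5,5,8a-trimethyl-2-methylidenedecahydronaphthalen-1-yl]butan-2-one, via methylidene ketal 12 (not isolated)
Conditions: KOt-Bu, toluene, 80 °C; then 1 M HCl, THF, 25 °C
Reagents that add atoms: water, O
Why: Wittig methylenation converts the hindered C8 ketone into the exocyclic C8=C17 alkene (any C9 epimerisation under the basic ylide conditions again leads to the equatorial chain), and dilute acid in the same flask hydrolyses the dioxolane to the C13 methyl ketone without isomerising the 1,1-disubstituted alkene.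

Step 6
Reactants: 13 4-[(1R,4aR,8aR)-5,5,8a-trimethyl-2-methylidenedecahydronaphthalen-1-yl]butan-2-one; 14 triethyl phosphonoacetate
Product: 15 ethyl (2E)-3-methyl-5-[(1R,4aR,8aR)-5,5,8a-trimethyl-2-methylidenedecahydronaphthalen-1-yl]pent-2-enoate (ethyl ent-copalate)
Conditions: NaH, THF, 0 → 65 °C
Reagents that add atoms: none
Why: Horner–Wadsworth–Emmons olefination of the unhindered methyl ketone with the sodium phosphonoacetate carbanion forms C13=C14 and should favour the (E)-ester (larger chain trans to the ester), the minor (Z)-isomer being removed by chromatography.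

Step 7
Reactants: 15 ethyl (2E)-3-methyl-5-[(1R,4aR,8aR)-5,5,8a-trimethyl-2-methylidenedecahydronaphthalen-1-yl]pent-2-enoate
Product: 16 (2E)-3-methyl-5-[(1R,4aR,8aR)-5,5,8a-trimethyl-2-methylidenedecahydronaphthalen-1-yl]pent-2-en-1-ol (ent-copalol)
Conditions: i-Bu2AlH (2.5 equiv), CH2Cl2, −78 °C; aq. potassium sodium tartrate
Reagents that add atoms: none
Why: 1,2-Reduction of the conjugated ester by i-Bu2AlH at low temperature gives the primary allylic alcohol without touching either alkene or any stereocentre.

Step 8
Reactants: 16 (2E)-3-methyl-5-[(1R,4aR,8aR)-5,5,8a-trimethyl-2-methylidenedecahydronaphthalen-1-yl]pent-2-en-1-ol; 17 2,2-dimethyl-1,3-dioxane-4,6-dione (Meldrum's acid)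
Product: 18 3-oxo-3-{[(2E)-3-methyl-5-[(1R,4aR,8aR)-5,5,8a-trimethyl-2-methylidenedecahydronaphthalen-1-yl]pent-2-en-1-yl]oxy}propanoic acid (CNP0107438.1)
Conditions: toluene, 90 °C
Reagents that add atoms: none
Why: The primary allylic alcohol opens Meldrum's acid by acyl transfer with loss of acetone, which delivers the hydrogen malonate directly under neutral conditions that spare the exocyclic alkene and the allylic ester.

**Compound list**

1 | (1S,5S)-(−)-verbenone, (1S,5S)-4,6,6-trimethylbicyclo[3.1.1]hept-3-en-2-one | CC1=CC(=O)[C@H]2C[C@@H]1C2(C)C | starting material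
2 | allyltrimethylsilane | C=CC[Si](C)(C)C | starting material
3 | (1S,4S,5S)-4-allyl-4,6,6-trimethylbicyclo[3.1.1]heptan-2-one (allyl anti to the CMe2 bridge) | C[C@]1(CC=C)CC(=O)[C@H]2C[C@@H]1C2(C)C | intermediate (not isolated)
4 | (3S,4S)-3-allyl-4-(2-chloropropan-2-yl)-3-methylcyclohexan-1-one | O=C1CC[C@H](C(C)(C)Cl)[C@@](C)(CC=C)C1 | intermediate (not isolated)
5 | (4aR,8aR)-7-chloro-5,5,8a-trimethyl-3,4,4a,5,6,7,8,8a-octahydronaphthalen-2(1H)-one (trans-fused; C2 epimers) | O=C1CC[C@@H]2C(C)(C)CC(Cl)C[C@@]2(C)C1 | intermediate
6 | (4aR,8aR)-7-chloro-5,5,8a-trimethyl-4a,5,6,7,8,8a-hexahydronaphthalen-2(1H)-one | O=C1C=C[C@@H]2C(C)(C)CC(Cl)C[C@@]2(C)C1 | intermediate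
7 | 2-(2-bromoethyl)-2-methyl-1,3-dioxolane | CC1(CCBr)OCCO1 | starting material
8 | lithium cross-conjugated dienolate of 6 (O–C8=C9 and C6=C7) | [Li+].[O-]C1=C[C@]2(C)CC(Cl)CC(C)(C)[C@H]2C=C1 | intermediate (not isolated)
9 | (4aR,8aR)-7-chloro-5,5,8a-trimethyl-1-[2-(2-methyl-1,3-dioxolan-2-yl)ethyl]-4a,5,6,7,8,8a-hexahydronaphthalen-2(1H)-one (C9 and C2 epimers) | O=C1C=C[C@@H]2C(C)(C)CC(Cl)C[C@@]2(C)C1CCC3(C)OCCO3 | intermediate
10 | (1S,4aR,8aR)-5,5,8a-trimethyl-1-[2-(2-methyl-1,3-dioxolan-2-yl)ethyl]octahydronaphthalen-2(1H)-one | O=C1CC[C@@H]2C(C)(C)CCC[C@@]2(C)[C@@H]1CCC3(C)OCCO3 | intermediate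
11 | methyltriphenylphosphonium bromide | C[P+](c1ccccc1)(c1ccccc1)c1ccccc1.[Br-] | starting material
12 | 2-methyl-2-{2-[(1R,4aR,8aR)-5,5,8a-trimethyl-2-methylidenedecahydronaphthalen-1-yl]ethyl}-1,3-dioxolane | C=C1CC[C@@H]2C(C)(C)CCC[C@@]2(C)[C@@H]1CCC3(C)OCCO3 | intermediate (not isolated)
13 | 4-[(1R,4aR,8aR)-5,5,8a-trimethyl-2-methylidenedecahydronaphthalen-1-yl]butan-2-one | C=C1CC[C@@H]2C(C)(C)CCC[C@@]2(C)[C@@H]1CCC(C)=O | intermediate
14 | triethyl phosphonoacetate | CCOC(=O)CP(=O)(OCC)OCC | starting material
15 | ethyl (2E)-3-methyl-5-[(1R,4aR,8aR)-5,5,8a-trimethyl-2-methylidenedecahydronaphthalen-1-yl]pent-2-enoate | C=C1CC[C@@H]2C(C)(C)CCC[C@@]2(C)[C@@H]1CC/C(C)=C/C(=O)OCC | intermediate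
16 | (2E)-3-methyl-5-[(1R,4aR,8aR)-5,5,8a-trimethyl-2-methylidenedecahydronaphthalen-1-yl]pent-2-en-1-ol | C=C1CC[C@@H]2C(C)(C)CCC[C@@]2(C)[C@@H]1CC/C(C)=C/CO | intermediate
17 | 2,2-dimethyl-1,3-dioxane-4,6-dione (Meldrum's acid) | CC1(C)OC(=O)CC(=O)O1 | starting material
18 | 3-oxo-3-{[(2E)-3-methyl-5-[(1R,4aR,8aR)-5,5,8a-trimethyl-2-methylidenedecahydronaphthalen-1-yl]pent-2-en-1-yl]oxy}propanoic acid | C=C1CC[C@@H]2C(C)(C)CCC[C@@]2(C)[C@@H]1CC/C(C)=C/COC(=O)CC(=O)O | target

**Totals.** Total step count: 8. Longest linear sequence: 8 steps (1 → 18).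

**Steps most likely to fail**

Step 1 (Proposed new method). What may go wrong: the cascade may stall, either because the titanium enolate is not turned over to the ketone or because the ring-opened cation rests as the tertiary chloride without closing. The Lewis acid may also trigger skeletal rearrangement of the pinane enone before allylation. The fallback sets out from 1 and comes back at 5; it runs the three events as separate steps of known type and keeps the enone away from a strong Lewis acid. Copper-catalysed conjugate addition of allylmagnesium bromide in the presence of Me3SiCl (CuBr·SMe2, THF, −78 °C) gives the trimethylsilyl enol ether F1, which is hydrolysed (1 M HCl, THF) to ketone 3, now isolated. The cyclobutane of 3 is cleaved with anhydrous HCl and catalytic AlCl3 in CH2Cl2 at −20 °C to the tertiary chloride 4, also isolated. Compound 4 is then cyclised with SnCl4 in CH2Cl2 at −78 → −20 °C (addition of a tertiary alkyl chloride across a terminal alkene) to 5.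

Step 3. What may go wrong: substitution at the hindered, neopentyl-type dienolate carbon by an unactivated primary bromide may be slow. Proton transfer (γ-deprotonation at C5 with loss of the ring-fusion configuration, or double alkylation) and elimination of HBr from 7 would then compete. The fallback sets out from 6 and comes back at 9; it makes the C9–C11 bond by conjugate addition instead of substitution. LiN(i-Pr)2 and Me3SiCl (THF, −78 °C) convert 6 into the cross-conjugated trimethylsilyl dienol ether F2. Mukaiyama–Michael addition of this ether to but-3-en-2-one (TiCl4, Ti(Oi-Pr)4, CH2Cl2, −78 °C) gives the enone methyl ketone F3. Chemoselective ketalisation of the saturated methyl ketone (ethane-1,2-diol, pyridinium p-toluenesulfonate, benzene, azeotropic removal of water; the conjugated C8 carbonyl reacts far more slowly) gives 9.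

Step 4. What may go wrong: the thermodynamic bias at C9 may be insufficient during the base equilibration, so that material with the chain axial is carried into the methylenation, where C9 is frozen. The fallback sets out from 9 and comes back at 10; it sets C9 under kinetic instead of thermodynamic control. After the dissolving-metal stage (NaOMe omitted) the crude ketone is treated with Me3SiCl, NaI and Et3N in MeCN at 25 °C to give the more substituted C8=C9 trimethylsilyl enol ether F4. MeLi (THF, 0 °C) releases the lithium enolate, which is protonated at −78 °C by 2,6-di-tert-butyl-4-methylphenol from the face opposite the axial C10 methyl, giving 10 with the chain equatorial.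

Further compounds
F1 | step 1 | trimethylsilyl enol ether of 3, [(4-allyl-4,6,6-trimethylbicyclo[3.1.1]hept-2-en-2-yl)oxy]trimethylsilane | C[C@]1(CC=C)C=C(O[Si](C)(C)C)[C@H]2C[C@@H]1C2(C)C
F2 | step 3 | trimethylsilyl dienol ether of 6 (Me3SiO–C8=C9 and C6=C7) | C[Si](C)(C)OC1=C[C@]2(C)CC(Cl)CC(C)(C)[C@H]2C=C1
F3 | step 3 | (4aR,8aR)-7-chloro-5,5,8a-trimethyl-1-(3-oxobutyl)-4a,5,6,7,8,8a-hexahydronaphthalen-2(1H)-one (C9 and C2 epimers) | O=C1C=C[C@@H]2C(C)(C)CC(Cl)C[C@@]2(C)C1CCC(C)=O
F4 | step 4 | C8=C9 trimethylsilyl enol ether of 10 | C[Si](C)(C)OC1=C(CCC3(C)OCCO3)[C@]2(C)CCCC(C)(C)[C@H]2CC1
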